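**Plan**
- Retrosynthesis: after removal of two silyl and two benzyl ethers, ring A is cut at C8–C8a, C5–C6, C7–C8 and C4a–C5. This leaves a 5-aryl-4-pyranon-2-yl α-diazo ketone that carries the protected C8 chain, and (triisopropylsilyloxy)ethyne as the C6–C7 unit.
- The diazo ketone is cut between the ketone carbon and the chain (Weinreb amide plus Grignard reagent) and between pyranone C5 and ring B (vinyl triflate of methyl comenate plus arylboronate).
- Forward order: the pyranone (later ring C) comes with comenic acid, ring B is joined by Suzuki–Miyaura coupling, the chain by acylation and diazo transfer, and ring A is made last by ketene–siloxyalkyne benzannulation; two deprotections finish.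
- Enabling feature: in ring A, O5 and O7 are meta, C6 carries H, C8 carries the alkyl chain, and the ring is fused at C4a–C8a to a pyranone whose C2=C3 bond is an enol-ether double bond. This is the pattern a vinylketene and a siloxyalkyne lay down around such a bond.
- Stereochemistry: the target has no stereocentre and no stereogenic double bond; only regiochemistry is controlled, by the polarity of the siloxyalkyne.

Key step: step 12

Remark: (triisopropylsilyloxy)ethyne is taken not to be purchasable and is therefore made (step 11); all transient stereocentres are racemic and vanish.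

Step 1
Reactants: 1 comenic acid (5-hydroxy-4-oxo-4H-pyran-2-carboxylic acid)
Product: 2 methyl 5-hydroxy-4-oxo-4H-pyran-2-carboxylate
Conditions: MeOH, H2SO4 (cat.), reflux
Reagents that add atoms: methanol CO
Why: Fischer esterification; the acid-stable pyranone and its enolic 5-hydroxyl are untouched.

Step 2
Reactants: 2 methyl 5-hydroxy-4-oxo-4H-pyran-2-carboxylate
Product: 3 methyl 4-oxo-5-{[(trifluoromethyl)sulfonyl]oxy}-4H-pyran-2-carboxylate
Conditions: Tf2O, pyridine, CH2Cl2, −20 → 0 °C
Reagents that add atoms: trifluoromethanesulfonic anhydride O=S(=O)(OS(=O)(=O)C(F)(F)F)C(F)(F)F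
Why: O-sulfonylation of the acidic enolic 5-hydroxyl of a 3-hydroxy-4-pyranone gives the vinyl triflate needed for cross-coupling.

Step 3
Reactants: 4 4-bromobenzene-1,3-diol (4-bromoresorcinol)
Product: 5 2,4-bis(benzyloxy)-1-bromobenzene
Conditions: BnBr, K2CO3, DMF, 60 °C
Reagents that add atoms: benzyl bromide BrCc1ccccc1
Why: double Williamson etherification; benzyl ethers survive the later basic, organometallic and photochemical steps and leave by neutral hydrogenolysis.

Step 4
Reactants: 5 2,4-bis(benzyloxy)-1-bromobenzene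
Product: 6 2-[2,4-bis(benzyloxy)phenyl]-4,4,5,5-tetramethyl-1,3,2-dioxaborolane
Conditions: B2pin2, Pd(dppf)Cl2 (3 mol %), KOAc, 1,4-dioxane, 90 °C
Reagents that add atoms: bis(pinacolato)diboron CC1(C)OB(OC1(C)C)B1OC(C)(C)C(C)(C)O1
Why: Miyaura borylation; the pinacol ester is chosen because free 2,4-dialkoxyphenylboronic acids protodeboronate easily.

Step 5
Reactants: 3 methyl 4-oxo-5-{[(trifluoromethyl)sulfonyl]oxy}-4H-pyran-2-carboxylate; 6 2-[2,4-bis(benzyloxy)phenyl]-4,4,5,5-tetramethyl-1,3,2-dioxaborolane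
Product: 7 methyl 5-[2,4-bis(benzyloxy)phenyl]-4-oxo-4H-pyran-2-carboxylate
Conditions: Pd(dppf)Cl2 (5 mol %), K3PO4, 1,4-dioxane/H2O (10:1), 70 °C
Reagents that add atoms: none
Why: Suzuki–Miyaura coupling; the electron-poor vinyl triflate next to the pyranone carbonyl adds readily to zerovalent palladium, and the mild phosphate base should spare the methyl ester.

Step 6
Reactants: 7 methyl 5-[2,4-bis(benzyloxy)phenyl]-4-oxo-4H-pyran-2-carboxylate
Product: 8 5-[2,4-bis(benzyloxy)phenyl]-N-methoxy-N-methyl-4-oxo-4H-pyran-2-carboxamide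
Conditions: MeNHOMe·HCl, AlMe3, CH2Cl2, 0 °C → rt
Reagents that add atoms: N,O-dimethylhydroxylamine hydrochloride CNOC.Cl
Why: Weinreb amidation of the activated 2-carboxylate by the preformed aluminium amide, mild enough to leave the pyranone ring closed.

Step 7
Reactants: 9 ethyl 4-bromobutanoate
Product: 10 5-bromo-2-methylpentan-2-ol
Conditions: MeMgBr (2.3 equiv), Et2O, 0 °C; aq. NH4Cl
Reagents that add atoms: methylmagnesium bromide C[Mg]Br
Why: twofold Grignard addition to the ester gives the tertiary alcohol; at 0 °C the magnesium alkoxide is too weak a nucleophile to displace the bromide and close a tetrahydrofuran.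

Step 8
Reactants: 10 5-bromo-2-methylpentan-2-ol
Product: 11 [(5-bromo-2-methylpentan-2-yl)oxy](triethyl)silane
Conditions: Et3SiOTf, 2,6-lutidine, CH2Cl2, 0 °C
Reagents that add atoms: triethylsilyl trifluoromethanesulfonate CC[Si](CC)(CC)OS(=O)(=O)C(F)(F)F
Why: silylation of a hindered tertiary alcohol with a silyl triflate; the ether masks the hydroxyl that would otherwise trap the ketene of step 12 as a δ-lactone, and it leaves with fluoride.

Step 9
Reactants: 11 [(5-bromo-2-methylpentan-2-yl)oxy](triethyl)silane; 8 5-[2,4-bis(benzyloxy)phenyl]-N-methoxy-N-methyl-4-oxo-4H-pyran-2-carboxamide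
Product: 13 1-{5-[2,4-bis(benzyloxy)phenyl]-4-oxo-4H-pyran-2-yl}-5-methyl-5-[(triethylsilyl)oxy]hexan-1-one, via alkylmagnesium bromide 12 (not isolated)
Conditions: Mg, THF, 40 °C; then 8, THF, −78 → −30 °C; aq. NH4Cl
Reagents that add atoms: none
Why: Grignard addition to a Weinreb amide; the chelated tetrahedral magnesium adduct prevents over-addition, and at low temperature the activated amide should react ahead of the vinylogous-ester carbonyl of the pyranone.

Step 10
Reactants: 13 1-{5-[2,4-bis(benzyloxy)phenyl]-4-oxo-4H-pyran-2-yl}-5-methyl-5-[(triethylsilyl)oxy]hexan-1-one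
Product: 15 1-{5-[2,4-bis(benzyloxy)phenyl]-4-oxo-4H-pyran-2-yl}-2-diazo-5-methyl-5-[(triethylsilyl)oxy]hexan-1-one, via trifluoroacetyl ketone 14 (not isolated)
Conditions: LiHMDS, THF, −78 °C; CF3CO2CH2CF3; then MsN3, Et3N, H2O (1 equiv), MeCN, rt
Reagents that add atoms: methanesulfonyl azide CS(=O)(=O)N=[N+]=[N-]; 2,2,2-trifluoroethyl trifluoroacetate O=C(OCC(F)(F)F)C(F)(F)F (its trifluoroacetyl group stays only in 14)
Why: detrifluoroacetylative diazo transfer (a deacylative Regitz diazo transfer): the only enolisable α-position is trifluoroacetylated through its lithium enolate, and the sulfonyl azide then delivers N2 with loss of the trifluoroacetyl group.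

Step 11
Reactants: 16 acetylene (ethyne)
Product: 19 (triisopropylsilyloxy)ethyne, via lithium acetylide 17 (not isolated), via lithium ethynolate 18 (not isolated)
Conditions: nBuLi, THF, −78 °C; tBuOOLi (from tBuOOH and LiHMDS), −78 → −10 °C; iPr3SiOTf, −78 °C
Reagents that add atoms: tert-butyl hydroperoxide, used as its lithium salt CC(C)(C)OO; triisopropylsilyl trifluoromethanesulfonate CC(C)[Si](C(C)C)(C(C)C)OS(=O)(=O)C(F)(F)F
Why: oxidation of a lithium acetylide to the lithium ynolate by lithium tert-butyl peroxide, then O-silylation with a bulky, hard silyl triflate, is the standard route from terminal alkynes to siloxyalkynes and is applied here to acetylene itself.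

Step 12
Reactants: 15 1-{5-[2,4-bis(benzyloxy)phenyl]-4-oxo-4H-pyran-2-yl}-2-diazo-5-methyl-5-[(triethylsilyl)oxy]hexan-1-one; 19 (triisopropylsilyloxy)ethyne
Product: 24 3-[2,4-bis(benzyloxy)phenyl]-5-hydroxy-8-{3-methyl-3-[(triethylsilyl)oxy]butyl}-7-{[tri(propan-2-yl)silyl]oxy}-4H-chromen-4-one, via pyranonyl ketene 20 (not isolated), via siloxycyclobutenone 21 (not isolated), via dienylketene 22 (not isolated), via dienone tautomer 23 (not isolated)
Conditions: 19 (3 equiv), blue LEDs (about 440 nm), degassed ClCH2CH2Cl, 25 °C; then 80 °C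
Reagents that add atoms: none
Why: Proposed new method: a 4-pyranon-2-yl α-diazo ketone has not served as ketene precursor in this annulation, the closest known reaction being the Danheiser benzannulation of vinyl and heteroaryl α-diazo ketones with siloxyalkynes through photochemical Wolff rearrangement, and the C2=C3 bond of the weakly aromatic pyranone, an enol-ether double bond, should act as the vinyl group at least as readily as a furan or thiophene bond. Loss of N2 with migration of the pyranonyl group to the diazo carbon (C8–C8a) should give ketene 20, whose carbonyl carbon bonds to the unsubstituted nucleophilic carbon of 19 in a regioselective [2+2] cycloaddition (C5–C6 and C7–C8) to cyclobutenone 21. Reversible four-electron ring opening gives dienylketene 22, and ring A closes by a thermal disrotatory six-electron electrocyclisation that joins the ketene carbon to pyranone C3 (C4a–C5); enolisation of dienone 23 then restores the pyranone and gives the C5 phenol. No stereocentre remains, since the quaternary carbon of 21 and C4a of 23 both become sp2. The step needs the orientation 5-OH, 6-H, 7-OSi, 8-alkyl, which the polarisation of the siloxyalkyne secures, and it needs Wolff migration to outrun a 1,2-hydride shift of the carbene into the chain, which direct photolysis with a good sp2 migrating group favours. Light near 440 nm should be absorbed by the conjugated diazo ketone alone, sparing the pyranone and the chromone product, whose C5 hydroxyl is hydrogen-bonded to C4=O and should not trap the ketene.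

Step 13
Reactants: 24 3-[2,4-bis(benzyloxy)phenyl]-5-hydroxy-8-{3-methyl-3-[(triethylsilyl)oxy]butyl}-7-{[tri(propan-2-yl)silyl]oxy}-4H-chromen-4-one
Product: 25 3-[2,4-bis(benzyloxy)phenyl]-5,7-dihydroxy-8-(3-hydroxy-3-methylbutyl)-4H-chromen-4-one
Conditions: Bu4NF, AcOH, THF, 0 °C → rt
Reagents that add atoms: none
Why: fluoride-mediated desilylation of the aryl and the tertiary alkyl silyl ether; acetic acid buffering keeps the medium from opening the chromone ring.

Step 14
Reactants: 25 3-[2,4-bis(benzyloxy)phenyl]-5,7-dihydroxy-8-(3-hydroxy-3-methylbutyl)-4H-chromen-4-one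
Product: 26 2,3-dehydrokievitone hydrate, 3-(2,4-dihydroxyphenyl)-5,7-dihydroxy-8-(3-hydroxy-3-methylbutyl)-4H-chromen-4-one
Conditions: H2 (1 atm), Pd/C (10 %), EtOAc/MeOH, rt
Reagents that add atoms: none
Why: hydrogenolysis of benzyl aryl ethers over palladium on carbon under neutral conditions; the chromone C2=C3 bond is reduced far more slowly, and the tertiary alcohol, which acid would cyclise onto O7, meets no acid.

**Compound list**
1 | comenic acid (5-hydroxy-4-oxo-4H-pyran-2-carboxylic acid) | OC(=O)c1cc(=O)c(O)co1 | starting material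
2 | methyl 5-hydroxy-4-oxo-4H-pyran-2-carboxylate | COC(=O)c1cc(=O)c(O)co1 | intermediate
3 | methyl 4-oxo-5-{[(trifluoromethyl)sulfonyl]oxy}-4H-pyran-2-carboxylate | COC(=O)c1cc(=O)c(OS(=O)(=O)C(F)(F)F)co1 | intermediate
4 | 4-bromobenzene-1,3-diol (4-bromoresorcinol) | Oc1ccc(Br)c(O)c1 | starting material
5 | 2,4-bis(benzyloxy)-1-bromobenzene | Brc1ccc(OCc2ccccc2)cc1OCc1ccccc1 | intermediate
6 | 2-[2,4-bis(benzyloxy)phenyl]-4,4,5,5-tetramethyl-1,3,2-dioxaborolane | CC1(C)OB(OC1(C)C)c1ccc(OCc2ccccc2)cc1OCc1ccccc1 | intermediate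
7 | methyl 5-[2,4-bis(benzyloxy)phenyl]-4-oxo-4H-pyran-2-carboxylate | COC(=O)c1cc(=O)c(-c2ccc(OCc3ccccc3)cc2OCc2ccccc2)co1 | intermediate
8 | 5-[2,4-bis(benzyloxy)phenyl]-N-methoxy-N-methyl-4-oxo-4H-pyran-2-carboxamide | CON(C)C(=O)c1cc(=O)c(-c2ccc(OCc3ccccc3)cc2OCc2ccccc2)co1 | intermediate
9 | ethyl 4-bromobutanoate | CCOC(=O)CCCBr | starting material
10 | 5-bromo-2-methylpentan-2-ol | CC(C)(O)CCCBr | intermediate
11 | [(5-bromo-2-methylpentan-2-yl)oxy](triethyl)silane | CC[Si](CC)(CC)OC(C)(C)CCCBr | intermediate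
12 | {4-methyl-4-[(triethylsilyl)oxy]pentyl}magnesium bromide (formed in the flask) | CC[Si](CC)(CC)OC(C)(C)CCC[Mg]Br | intermediate
13 | 1-{5-[2,4-bis(benzyloxy)phenyl]-4-oxo-4H-pyran-2-yl}-5-methyl-5-[(triethylsilyl)oxy]hexan-1-one | CC[Si](CC)(CC)OC(C)(C)CCCC(=O)c1cc(=O)c(-c2ccc(OCc3ccccc3)cc2OCc2ccccc2)co1 | intermediate
14 | 1-{5-[2,4-bis(benzyloxy)phenyl]-4-oxo-4H-pyran-2-yl}-4,4,4-trifluoro-2-{3-methyl-3-[(triethylsilyl)oxy]butyl}butane-1,3-dione (racemic, formed in the flask) | CC[Si](CC)(CC)OC(C)(C)CCC(C(=O)C(F)(F)F)C(=O)c1cc(=O)c(-c2ccc(OCc3ccccc3)cc2OCc2ccccc2)co1 | intermediate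
15 | 1-{5-[2,4-bis(benzyloxy)phenyl]-4-oxo-4H-pyran-2-yl}-2-diazo-5-methyl-5-[(triethylsilyl)oxy]hexan-1-one | CC[Si](CC)(CC)OC(C)(C)CCC(=[N+]=[N-])C(=O)c1cc(=O)c(-c2ccc(OCc3ccccc3)cc2OCc2ccccc2)co1 | intermediate
16 | acetylene (ethyne) | C#C | starting material
17 | lithium acetylide (formed in the flask) | [Li]C#C | intermediate
18 | lithium ethynolate (formed in the flask) | [Li]OC#C | intermediate
19 | (triisopropylsilyloxy)ethyne, (ethynyloxy)tri(propan-2-yl)silane | C#CO[Si](C(C)C)(C(C)C)C(C)C | intermediate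
20 | 2-{5-[2,4-bis(benzyloxy)phenyl]-4-oxo-4H-pyran-2-yl}-5-methyl-5-[(triethylsilyl)oxy]hex-1-en-1-one (ketene, formed in the flask) | O=C=C(CCC(C)(C)O[Si](CC)(CC)CC)c1cc(=O)c(-c2ccc(OCc3ccccc3)cc2OCc2ccccc2)co1 | intermediate
21 | 4-{5-[2,4-bis(benzyloxy)phenyl]-4-oxo-4H-pyran-2-yl}-4-{3-methyl-3-[(triethylsilyl)oxy]butyl}-3-{[tri(propan-2-yl)silyl]oxy}cyclobut-2-en-1-one (racemic, formed in the flask) | O=C1C=C(O[Si](C(C)C)(C(C)C)C(C)C)C1(CCC(C)(C)O[Si](CC)(CC)CC)c1cc(=O)c(-c2ccc(OCc3ccccc3)cc2OCc2ccccc2)co1 | intermediate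
22 | (3E)-4-{5-[2,4-bis(benzyloxy)phenyl]-4-oxo-4H-pyran-2-yl}-7-methyl-7-[(triethylsilyl)oxy]-3-{[tri(propan-2-yl)silyl]oxy}octa-1,3-dien-1-one (dienylketene, formed in the flask) | O=C=C/C(O[Si](C(C)C)(C(C)C)C(C)C)=C(/CCC(C)(C)O[Si](CC)(CC)CC)c1cc(=O)c(-c2ccc(OCc3ccccc3)cc2OCc2ccccc2)co1 | intermediate
23 | 3-[2,4-bis(benzyloxy)phenyl]-8-{3-methyl-3-[(triethylsilyl)oxy]butyl}-7-{[tri(propan-2-yl)silyl]oxy}-4aH-chromene-4,5-dione (racemic, formed in the flask) | O=C1C=C(O[Si](C(C)C)(C(C)C)C(C)C)C(CCC(C)(C)O[Si](CC)(CC)CC)=C2OC=C(-c3ccc(OCc4ccccc4)cc3OCc3ccccc3)C(=O)C12 | intermediate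
24 | 3-[2,4-bis(benzyloxy)phenyl]-5-hydroxy-8-{3-methyl-3-[(triethylsilyl)oxy]butyl}-7-{[tri(propan-2-yl)silyl]oxy}-4H-chromen-4-one | CC[Si](CC)(CC)OC(C)(C)CCc1c(O[Si](C(C)C)(C(C)C)C(C)C)cc(O)c2c(=O)c(-c3ccc(OCc4ccccc4)cc3OCc3ccccc3)coc12 | intermediate
25 | 3-[2,4-bis(benzyloxy)phenyl]-5,7-dihydroxy-8-(3-hydroxy-3-methylbutyl)-4H-chromen-4-one | CC(C)(O)CCc1c(O)cc(O)c2c(=O)c(-c3ccc(OCc4ccccc4)cc3OCc3ccccc3)coc12 | intermediate
26 | 2,3-dehydrokievitone hydrate, 3-(2,4-dihydroxyphenyl)-5,7-dihydroxy-8-(3-hydroxy-3-methylbutyl)-4H-chromen-4-one | CC(C)(O)CCc1c(O)cc(O)c2c(=O)c(-c3ccc(O)cc3O)coc12 | target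

**Step count and risks**
Total steps: 14. Longest linear sequence: 9 steps (1, 2, 5, 6, 9, 10, 12, 13, 14).

Steps most likely to fail:

1. Step 12. The carbene may shift a hydride from the chain instead of rearranging, the ketene may dimerise before it meets the alkyne, the electrocyclisation onto pyranone C3 may stall at the cyclobutenone, or the pyranone may photoisomerise.
Fallback with known chemistry, setting out from boronate 6 and coming back at target 26: ring A is taken preformed and the isoflavone is closed around it. Commercial 2,4,6-trihydroxyacetophenone would be dibenzylated (BnBr, K2CO3, DMF; the chelated hydroxyl stays free) to 1-[2,4-bis(benzyloxy)-6-hydroxyphenyl]ethanone F1. Iodination ortho to the free hydroxyl with benzyltrimethylammonium dichloroiodate and CaCO3 in CH2Cl2/MeOH would give 1-[4,6-bis(benzyloxy)-2-hydroxy-3-iodophenyl]ethanone F2. Hydroboration of 2-methylbut-3-en-2-ol with 9-BBN would give 9-(3-hydroxy-3-methylbutyl)-9-borabicyclo[3.3.1]nonane F3, and B-alkyl Suzuki–Miyaura coupling of F2 with F3 (Pd(dppf)Cl2, aqueous K3PO4, THF/DMF) would give 1-[4,6-bis(benzyloxy)-2-hydroxy-3-(3-hydroxy-3-methylbutyl)phenyl]ethanone F4. Condensation with N,N-dimethylformamide dimethyl acetal would give the enaminone (2E)-1-[4,6-bis(benzyloxy)-2-hydroxy-3-(3-hydroxy-3-methylbutyl)phenyl]-3-(dimethylamino)prop-2-en-1-one F5, and iodine in CHCl3/pyridine would close it to 5,7-bis(benzyloxy)-8-(3-hydroxy-3-methylbutyl)-3-iodo-4H-chromen-4-one F6. Suzuki–Miyaura coupling of F6 with 6 (Pd(dppf)Cl2, K2CO3, dioxane/H2O) would give 5,7-bis(benzyloxy)-3-[2,4-bis(benzyloxy)phenyl]-8-(3-hydroxy-3-methylbutyl)-4H-chromen-4-one F7, and hydrogenolysis over Pd/C would remove all four benzyl groups to give 26.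

2. Step 11. The ynolate may be silylated on carbon to a silylketene, lithium acetylide may disproportionate on warming, and the volatile product may be lost on isolation.
Fallback setting out from diazo ketone 15 and coming back at 25: an alkyl ynol ether, which cannot silylate on carbon, replaces the siloxyalkyne. 2-(Trimethylsilyl)ethanol would be treated with NaH and trichloroethylene in THF to give {2-[(E)-1,2-dichloroethenyloxy]ethyl}(trimethyl)silane F8. nBuLi at −78 °C (elimination, chlorine–lithium exchange, then MeOH quench) would give [2-(ethynyloxy)ethyl](trimethyl)silane F9. Benzannulation of 15 with F9 under the conditions of step 12 should give 3-[2,4-bis(benzyloxy)phenyl]-5-hydroxy-8-{3-methyl-3-[(triethylsilyl)oxy]butyl}-7-[2-(trimethylsilyl)ethoxy]-4H-chromen-4-one F10. Bu4NF in THF at 50 °C should then remove the triethylsilyl group and, by β-elimination, the 2-(trimethylsilyl)ethyl group to give 25.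

3. Step 9. The Grignard reagent may attack the pyranone (C4 carbonyl or C6) in competition with the Weinreb amide.
Fallback setting out from ester 7 and coming back at ketone 13: a mild organozinc reagent and palladium catalysis replace the Grignard addition. Ester 7 would be saponified (LiOH, THF/H2O, 0 °C) to 5-[2,4-bis(benzyloxy)phenyl]-4-oxo-4H-pyran-2-carboxylic acid F11 and converted with oxalyl chloride and catalytic DMF into 5-[2,4-bis(benzyloxy)phenyl]-4-oxo-4H-pyran-2-carbonyl chloride F12. Bromide 11 would be turned with Zn dust and LiCl in THF into {4-methyl-4-[(triethylsilyl)oxy]pentyl}zinc bromide F13. Negishi-type acylation of F12 with F13 (Pd(PPh3)4, THF, rt) would give 13.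

**Further compounds**
F1 | step 12 | 1-[2,4-bis(benzyloxy)-6-hydroxyphenyl]ethanone | CC(=O)c1c(O)cc(OCc2ccccc2)cc1OCc1ccccc1
F2 | step 12 | 1-[4,6-bis(benzyloxy)-2-hydroxy-3-iodophenyl]ethanone | CC(=O)c1c(O)c(I)c(OCc2ccccc2)cc1OCc1ccccc1
F3 | step 12 | 9-(3-hydroxy-3-methylbutyl)-9-borabicyclo[3.3.1]nonane | CC(C)(O)CCB1C2CCCC1CCC2
F4 | step 12 | 1-[4,6-bis(benzyloxy)-2-hydroxy-3-(3-hydroxy-3-methylbutyl)phenyl]ethanone | CC(=O)c1c(O)c(CCC(C)(C)O)c(OCc2ccccc2)cc1OCc1ccccc1
F5 | step 12 | (2E)-1-[4,6-bis(benzyloxy)-2-hydroxy-3-(3-hydroxy-3-methylbutyl)phenyl]-3-(dimethylamino)prop-2-en-1-one | CN(C)/C=C/C(=O)c1c(O)c(CCC(C)(C)O)c(OCc2ccccc2)cc1OCc1ccccc1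
F6 | step 12 | 5,7-bis(benzyloxy)-8-(3-hydroxy-3-methylbutyl)-3-iodo-4H-chromen-4-one | CC(C)(O)CCc1c(OCc2ccccc2)cc(OCc2ccccc2)c2c(=O)c(I)coc12
F7 | step 12 | 5,7-bis(benzyloxy)-3-[2,4-bis(benzyloxy)phenyl]-8-(3-hydroxy-3-methylbutyl)-4H-chromen-4-one | CC(C)(O)CCc1c(OCc2ccccc2)cc(OCc2ccccc2)c2c(=O)c(-c3ccc(OCc4ccccc4)cc3OCc3ccccc3)coc12
F8 | step 11 | {2-[(E)-1,2-dichloroethenyloxy]ethyl}(trimethyl)silane | C[Si](C)(C)CCO/C(Cl)=C\Cl
F9 | step 11 | [2-(ethynyloxy)ethyl](trimethyl)silane | C[Si](C)(C)CCOC#C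
F10 | step 11 | 3-[2,4-bis(benzyloxy)phenyl]-5-hydroxy-8-{3-methyl-3-[(triethylsilyl)oxy]butyl}-7-[2-(trimethylsilyl)ethoxy]-4H-chromen-4-one | CC[Si](CC)(CC)OC(C)(C)CCc1c(OCC[Si](C)(C)C)cc(O)c2c(=O)c(-c3ccc(OCc4ccccc4)cc3OCc3ccccc3)coc12
F11 | step 9 | 5-[2,4-bis(benzyloxy)phenyl]-4-oxo-4H-pyran-2-carboxylic acid | OC(=O)c1cc(=O)c(-c2ccc(OCc3ccccc3)cc2OCc2ccccc2)co1
F12 | step 9 | 5-[2,4-bis(benzyloxy)phenyl]-4-oxo-4H-pyran-2-carbonyl chloride | O=C(Cl)c1cc(=O)c(-c2ccc(OCc3ccccc3)cc2OCc2ccccc2)co1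
F13 | step 9 | {4-methyl-4-[(triethylsilyl)oxy]pentyl}zinc bromide | CC[Si](CC)(CC)OC(C)(C)CCC[Zn]Br
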